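At early times, what does Wednesday's run, the flask asked about, show?

A burst that dies. Product reaches 63.0 % by 5.00 min, yet the last 20.0 min add 2.6 percentage points, while 18.7 % of the substrate has still not appeared as product. So I look at the catalyst.

common to all: free enzyme 0.1 mol%; impurity 24 µM; temperature 37 °C
- Wednesday's: substrate 0.10 M; the very flask that is asked about, followed so far
- Thursday's: substrate 0.15 M; run made earlier
- flask: substrate 0.10 M; time 1.0 h

| Wednesday's: time / min | Wednesday's: product / % | Thursday's: time / min | Thursday's: product / % |
|---|---|---|---|
| 5.00 | 63.0 | 2.50 | 53.6 |
| 15.0 | 73.3 | 5.00 | 59.3 |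
| 30.0 | 77.7 | 8.00 | 63.7 |
| 40.0 | 78.7 | 10.0 | 66.4 |
| 60.0 | 81.3 | 12.0 | 66.2 |

(readings scatter by 0.5 percentage points)

- product that was removed still counts
- additions bring no volume worth counting
- the earlier runs do not show what temperature does; that part of a forecast is a guess

- autumn: at 1.0 h add free enzyme, 100 % of the amount charged, then wait 20 min
- winter: at 1.0 h raise the temperature by 15 K, then wait 20 min
- midnight: at 1.0 h take out 90 % of the product then present, then wait 20 min
- noon: change nothing and wait 20 min more

- product, in percent of the substrate first charged, at 1.0 h
- what to do for the largest gain in product; "none" if nothing gains more than 2 percentage points (autumn / winter / midnight / noon / none)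
- product present, with what was taken out counted in, in percent of the substrate first charged, after autumn
- product present, with what was taken out counted in, in percent of the substrate first charged, after winter

What could take free enzyme away?

The impurity is my suspect, and I assume it binds free enzyme one to one. Divide the rate at which c(impurity) falls by the rate at which c(free enzyme) falls on that step: the same expression stands above and below, the ratio is one, and time drops out, however fast the step runs. So I carry the poison share, impurity charged per free enzyme charged: 0.240. The impurity would be the limiting reagent of that step, with 24 µM against 100 µM of free enzyme.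

Thursday's share is 0.160, lower, yet its product at 5.00 min reads 59.3 % against Wednesday's reading of 63.0 % at 5.00 min. Doesn't that sink you?

As a rule for yield, yes. The share is an account of catalyst. On that step alone the flask loses 24.0 % of the free enzyme charged and keeps 76.0 %, more than it loses, so the stalling needs a further cause.

Then what is it good for?

For the addition at 1.0 h. If the impurity has reacted by then, the new enzyme pays no share. I commit to about 81.3 % now, and to autumn.

The forecast says 81 %, autumn, 92 % after autumn and 84 % after winter, with the ground that “Fresh enzyme should restart the burst, damped by accumulated product and low substrate”.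

The flask gives 80.8 %. Autumn gains 12 points, to 92.4 %; midnight gains 4.9 points, noon 0.85 points, and winter 0.24 points, to 81.1 %.

    free enzyme → unfolded enzyme (k = 0.00710 min⁻¹, Ea = 226 kJ mol⁻¹)
    substrate + free enzyme → product + free enzyme, rate k2*[substrate]*[free enzyme]/(1 + ([substrate]/Km2) + ([product]/Kp2)) (0.200 M, 1.90 mM, k = 1.30 × 10⁵ M⁻¹ min⁻¹, Ea = 37.0 kJ mol⁻¹)
    substrate + free enzyme → spent catalyst A (k = 0.610 M⁻¹ min⁻¹, Ea = 49.0 kJ mol⁻¹)
    2 free enzyme → spent catalyst B (k = 4100 M⁻¹ min⁻¹, Ea = 50.0 kJ mol⁻¹)
    free enzyme + impurity → spent catalyst C (k = 49000 M⁻¹ min⁻¹, Ea = 38.0 kJ mol⁻¹)
    (constants at 37 °C)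

By 6.00 min spent catalyst C in the flask holds 24.0 % of the enzyme charged, the share, with impurity at 0.0192 % of its own charge. A run that shows the forecast's 81 % wrong for a changed charge is the neighbouring flask, the same recipe with 9.6 × 10⁻⁵ M of impurity, which reads 38.2 % at 60.0 min. Its share is 0.960. There free enzyme stands at 0 %, spent catalyst C at 85.6 % of the enzyme charged, below the share, and impurity at 11 % of its own charge, with 62 % of the substrate remaining.

(The runs stem from a simulated flask with constants of no real substance; the scatter is artificial.)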